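A curve that bends is easily taken for a curve that ends, and the two give different numbers.

| flask | electrophile | nucleophile | free base | remark | time |
|---|---|---|---|---|---|
| cedar | 5 mM | 1.8 equiv | 0.56 equiv | run made earlier |  |
| elm | 5 mM | 1.8 equiv | 2.7 equiv | run made earlier |  |
| Sunday's | 5.0 mM | 1.80 equiv | 1.10 equiv |  | 2.0 min |
| Friday's | 5.0 mM | 1.80 equiv | 2.20 equiv |  | 2.0 min |
| Tuesday's | 5.0 mM | 1.80 equiv | 4.40 equiv |  | 2.0 min |

| run | time / s | electrophile / % | target / % |
|---|---|---|---|
| cedar | 10.0 | 31 | 66 |
| cedar | 12.0 | 24 | 71 |
| cedar | 25.0 | 17 | 80 |
| cedar | 40.0 | 11 | 86 |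
| cedar | 50.0 | 14 | 89 |
| cedar | 60.0 | 9 | 92 |
| cedar | 80.0 | 9 | 96 |
| elm | 10.0 | 30 | 68 |
| elm | 12.0 | 27 | 75 |
| elm | 25.0 | 18 | 83 |
| elm | 40.0 | 15 | 88 |
| elm | 50.0 | 11 | 93 |
| elm | 60.0 | 9 | 93 |
| elm | 80.0 | 7 | 91 |

(readings scatter by 2 percentage points)

1. part of the electrophile that has reacted at the end, Sunday's
2. part of the electrophile that has reacted at the end, Friday's
3. part of the electrophile that has reacted at the end, Tuesday's
4. what raising the equivalents of free base from its lowest to its highest value here does to the part of the electrophile that has reacted (changes below 5 percentage points count as none) (it falls / no change / it rises)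



Start from the zero of the scale: suppose the free base does nothing, so that cedar and elm, whose free base differs by a factor of 4.82, are one flask run twice. Their electrophile readings differ by 2 percentage points at the last reading, and two readings of this scatter typically differ by about 2.8 points. So I pool the two runs and expect no change, though Tuesday's charge lies beyond both.

Now follow the electrophile, the limiting reagent. The pooled readings at 25.0 s and 60.0 s give τ = 36.5 s, the tail half-life: the time in which the electrophile still present falls by a factor of two. Two extreme flasks bracket the answer. If the pace of the first 10.0 s held, with a half-life of 5.84 s, then 2.0 min would leave hardly any electrophile. If the flask stopped at 60.0 s, 91.0 % would have reacted. The readings speak against the first, since τ is longer than that early half-life. Against the second I only assume that the tail goes on falling, which the scatter at 80.0 s cannot test. Holding τ from 60.0 s leaves 2.88 %, so my reckoning is 97.1 % reacted in each flask.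

The forecast gives 93 %, 93 % and 93 % with no change, on the reading that the slowing “suggests a plateau, from reversibility or inhibition”, and this is less than my figure.

The flasks give 98.1 %, 98.1 % and 98.1 %, a spread of 0.018 points, so the answer on raising the free base is no change.

    electrophile + nucleophile → acid set free + target (k = 28.0 L mol⁻¹ s⁻¹)
    nucleophile + acid set free ⇌ protonated nucleophile, settled at all times (K = 7.60 × 10⁵ L mol⁻¹)
    acid set free + free base ⇌ salt of the base (K = 5.60 × 10⁵ L mol⁻¹, k = 72.0 L mol⁻¹ s⁻¹)
    acid set free → by-product carried off (k = 3.00 s⁻¹)
    2 free base → self-condensation product (k = 7.20 L mol⁻¹ s⁻¹)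

At 1.00 min Sunday's held 3.66 mM of protonated nucleophile, with 8.29 % of the charged nucleophile free. From the 8.18 % electrophile of that moment, τ leaves 2.62 % at 2.00 min, and Sunday's holds 1.87 %. Carried from the pooled 25.0 s readings to 30 s, τ leaves 15.9 %, and Tuesday's flask stopped at that time holds 15.3 %.

All runs stem from a simulated flask for an exercise; noise was put on by code.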